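**Retrosynthetic overview**
- The side-chain carbinol comes from a catalyst-controlled reduction of a dienone. The dienone comes from a ring-bound 2-substituted allylic chloride and the enolate of 3-methylbut-3-en-2-one; the allylic chloride comes from ene-type chlorination of the isopropenyl group.
- The secondary C–Cl bond comes from the secondary C–OH with retention (neighbouring bromine).
- Key disconnection: the tertiary C–O bond comes from the tertiary allylic C–H. The oxygen is delivered through a selenium tether from the cis-1,3 (diaxial) secondary hydroxyl.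
- The tertiary C–Br bond and that secondary hydroxyl come from trans-diaxial HBr opening of cis-limonene oxide.
- No ring is formed. The cyclohexane ring and its one stereocentre are bought with limonene oxide and control the three ring stereocentres; the side-chain stereocentre is set last.

Assumption: commercial (+)-limonene oxide (about 1:1 cis/trans, both 4R) is used as bought; only its cis isomer is productive in step 1, so that step cannot exceed about half of the material.

**Step 1**
Reactants: 1 (4R)-limonene 1,2-oxide (commercial cis/trans mixture)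
Product: 2 (1S,2S,5R)-2-bromo-2-methyl-5-(prop-1-en-2-yl)cyclohexan-1-ol
Conditions: 48% aq HBr (0.5 equiv based on the mixture), Et2O, −20 °C; chromatography (trans epoxide recovered)
Reagents that add atoms: hydrogen bromide (Br)
Why: Acid-mediated epoxide opening to a halohydrin: only in the cis epoxide do Markovnikov attack at the tertiary carbon and trans-diaxial (Fürst–Plattner) opening coincide, so bromide enters the tertiary carbon with inversion, the secondary C–O bond keeps its configuration, and the axial OH ends up on the same face as the ring C–H next to the isopropenyl group.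

**Step 2**
Reactants: 2 (1S,2S,5R)-2-bromo-2-methyl-5-(prop-1-en-2-yl)cyclohexan-1-ol
Product: 6 (1S,3S,4S)-4-bromo-4-methyl-1-(prop-1-en-2-yl)cyclohexane-1,3-diol, via hydrogen selenite ester 3 (not isolated), via cyclic allyl seleninate 4 (not isolated), via cyclic selenium diester 5 (not isolated)
Conditions: SeO2 (1.2 equiv), 4 Å MS, 1,4-dioxane, 40 °C; then aq NaHCO3
Reagents that add atoms: selenium dioxide (O=[Se]=O)
Why: Proposed new method: a hydroxyl-tethered Riley oxidation, in which the axial secondary alcohol forms its hydrogen selenite ester and the tetravalent selenium, held 1,3-diaxial to the tertiary allylic C–H, undergoes an intramolecular ene reaction with the isopropenyl group (Se to the CH2 terminus, H from the ring carbon, the position selenium dioxide also attacks in limonene itself); the seven-membered allyl seleninate can then do its [2,3]-sigmatropic shift only on the face that carries the tether, so oxygen replaces hydrogen with retention and hydrolysis of the divalent selenium diester gives the cis-1,3-diol; the closest known reaction is the untethered selenium dioxide allylic hydroxylation (ene, then [2,3] shift), which has no facial control at such a centre.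

**Step 3**
Reactants: 6 (1S,3S,4S)-4-bromo-4-methyl-1-(prop-1-en-2-yl)cyclohexane-1,3-diol
Product: 9 (1S,3S,4S)-4-bromo-3-chloro-4-methyl-1-(prop-1-en-2-yl)cyclohexan-1-ol, via alkoxyphosphonium chloride 7 (not isolated), via bromonium chloride 8 (not isolated)
Conditions: PPh3, CCl4, MeCN, 0 to 40 °C
Reagents that add atoms: carbon tetrachloride (ClC(Cl)(Cl)Cl)
Why: Appel chlorination with neighbouring-group participation: only the secondary hydroxyl is activated, the anti-periplanar axial bromine displaces the phosphine oxide to give a bromonium ion, and chloride reopens it trans-diaxially at the secondary carbon (as nucleophiles do with steroidal 5,6-bromonium ions), so chlorine replaces OH with net retention and bromine stays on the tertiary carbon.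

**Step 4**
Reactants: 9 (1S,3S,4S)-4-bromo-3-chloro-4-methyl-1-(prop-1-en-2-yl)cyclohexan-1-ol
Product: 10 (1S,3S,4S)-4-bromo-3-chloro-1-(3-chloroprop-1-en-2-yl)-4-methylcyclohexan-1-ol
Conditions: NCS (1.1 equiv), PhSeCl (10 mol %), CH2Cl2, 25 °C
Reagents that add atoms: N-chlorosuccinimide (O=C1CCC(=O)N1Cl)
Why: Selenium-catalysed ene-type allylic chlorination: the 1,1-disubstituted alkene now has allylic hydrogens only on its methyl group (the ring carbon is quaternary), so the 2-substituted allyl chloride is the only regioisomer and no stereocentre is touched.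

**Step 5**
Reactants: 10 (1S,3S,4S)-4-bromo-3-chloro-1-(3-chloroprop-1-en-2-yl)-4-methylcyclohexan-1-ol, 11 3-methylbut-3-en-2-one
Product: 13 6-[(1S,3S,4S)-4-bromo-3-chloro-1-hydroxy-4-methylcyclohexyl]-2-methylhepta-1,6-dien-3-one, via lithium enolate 12 (not isolated)
Conditions: 11 (2.3 equiv), LiN(iPr)2 (2.2 equiv), THF, −78 °C; then 10, DMPU, −78 to −30 °C
Reagents that add atoms: none
Why: Kinetic enolate alkylation (SN2 at the primary allylic chloride): the cross-conjugated lithium enolate formed at the methyl group of 11 is C-alkylated at low temperature, one equivalent being consumed by the free tertiary hydroxyl, and the ring stereocentres are not involved.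

**Step 6**
Reactants: 13 6-[(1S,3S,4S)-4-bromo-3-chloro-1-hydroxy-4-methylcyclohexyl]-2-methylhepta-1,6-dien-3-one
Product: 14 (1S,3S,4S)-4-bromo-3-chloro-1-[(5R)-5-hydroxy-6-methylhepta-1,6-dien-2-yl]-4-methylcyclohexan-1-ol
Conditions: (S)-Me-CBS oxazaborolidine (0.2 equiv), catecholborane (3 equiv), toluene, −78 °C; then MeOH, pH 7 buffer
Reagents that add atoms: none
Why: Corey–Bakshi–Shibata reduction: the (S)-oxazaborolidine treats the isopropenyl group as the large substituent and delivers hydride to give the (R)-allylic alcohol under reagent control, while catecholborane leaves the two 1,1-disubstituted alkenes and both halides alone.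

**Compound list**
1 | (4R)-limonene 1,2-oxide, commercial mixture of the cis (1R,2S,4R) and trans (1S,2R,4R) epoxides | C=C(C)[C@@H]1CCC2(C)OC2C1 | starting material
2 | (1S,2S,5R)-2-bromo-2-methyl-5-(prop-1-en-2-yl)cyclohexan-1-ol | C=C(C)[C@@H]1CC[C@](C)(Br)[C@@H](O)C1 | intermediate
3 | (1S,2S,5R)-2-bromo-2-methyl-5-(prop-1-en-2-yl)cyclohexyl hydrogen selenite | C=C(C)[C@@H]1CC[C@](C)(Br)[C@@H](O[Se](=O)O)C1 | intermediate
4 | cyclic allyl seleninate (seven-membered ring joining the secondary oxygen through Se(=O) to the former alkene CH2, ring carbon now part of a tetrasubstituted alkene) | CC1=C2CC[C@](C)(Br)[C@H](C2)O[Se](=O)C1 | intermediate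
5 | cyclic divalent selenium diester of the cis-1,3-diol (1,3,2-dioxaselenane bridging the tertiary and secondary oxygens) | C=C(C)[C@]1(O[Se]O2)CC[C@](C)(Br)[C@@H]2C1 | intermediate
6 | (1S,3S,4S)-4-bromo-4-methyl-1-(prop-1-en-2-yl)cyclohexane-1,3-diol | C=C(C)[C@]1(O)CC[C@](C)(Br)[C@@H](O)C1 | intermediate
7 | triphenylphosphonium ether of the secondary hydroxyl of 6, chloride salt | C=C(C)[C@]1(O)CC[C@](C)(Br)[C@@H](O[P+](c2ccccc2)(c2ccccc2)c2ccccc2)C1.[Cl-] | intermediate
8 | bromonium ion bridging the tertiary and secondary ring carbons on the face opposite the tertiary hydroxyl, chloride salt | C=C(C)[C@]1(O)CC[C@]2(C)[Br+][C@@H]2C1.[Cl-] | intermediate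
9 | (1S,3S,4S)-4-bromo-3-chloro-4-methyl-1-(prop-1-en-2-yl)cyclohexan-1-ol | C=C(C)[C@]1(O)CC[C@](C)(Br)[C@@H](Cl)C1 | intermediate
10 | (1S,3S,4S)-4-bromo-3-chloro-1-(3-chloroprop-1-en-2-yl)-4-methylcyclohexan-1-ol | C=C(CCl)[C@]1(O)CC[C@](C)(Br)[C@@H](Cl)C1 | intermediate
11 | 3-methylbut-3-en-2-one | CC(=O)C(C)=C | starting material
12 | lithium 3-methylbuta-1,3-dien-2-olate | C=C([O-])C(C)=C.[Li+] | intermediate
13 | 6-[(1S,3S,4S)-4-bromo-3-chloro-1-hydroxy-4-methylcyclohexyl]-2-methylhepta-1,6-dien-3-one | C=C(C)C(=O)CCC(=C)[C@]1(O)CC[C@](C)(Br)[C@@H](Cl)C1 | intermediate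
14 | (1S,3S,4S)-4-bromo-3-chloro-1-[(5R)-5-hydroxy-6-methylhepta-1,6-dien-2-yl]-4-methylcyclohexan-1-ol | C=C(C)[C@H](O)CCC(=C)[C@]1(O)CC[C@](C)(Br)[C@@H](Cl)C1 | target

**Step count and risks**
Total steps: 6. Longest linear sequence: 6 (1 to 14).

Steps most likely to fail:

Step 2 (the new reaction). The selenite ester may oxidize the secondary alcohol to the ketone, or the untethered ene pathway may compete and give the other epimer or the methyl-oxidized product. The fallback uses known reactions, sets out from 2 and comes back at 9. Appel chlorination of 2 (PPh3, CCl4, retention through the bromonium ion) gives (1S,2S,4R)-1-bromo-2-chloro-1-methyl-4-(prop-1-en-2-yl)cyclohexane F1. Ozonolysis in MeOH at −78 °C followed by FeSO4·7H2O and TEMPO cleaves the isopropenyl group and traps the ring radical as 1-{[(3S,4S)-4-bromo-3-chloro-4-methylcyclohexyl]oxy}-2,2,6,6-tetramethylpiperidine F2, which mCPBA oxidizes to (3S,4S)-4-bromo-3-chloro-4-methylcyclohexan-1-one F3. Isopropenylmagnesium bromide with CeCl3 (THF, −78 °C) then adds from the equatorial side, away from the axial chlorine, and gives 9. The tertiary carbinol is then set by carbonyl addition instead of C–H oxidation.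

Step 3. The bromonium ion may open at the tertiary carbon (giving the halogen-swapped isomer), or the tertiary hydroxyl may close a transannular ether. The fallback sets out from 1 (its trans epoxide, recovered from step 1) and comes back at 9. LiCl/AcOH in THF opens the trans epoxide at the secondary carbon to (1S,2S,4R)-2-chloro-1-methyl-4-(prop-1-en-2-yl)cyclohexan-1-ol F4. TMSBr (CH2Cl2, −20 °C) then replaces the tertiary hydroxyl through the chloronium ion, where Markovnikov and diaxial opening agree, and gives the bromochloride F1 of the step 2 fallback, which is carried through F2 and F3 to 9 as described there. The halogens are thus installed in the opposite order, before the tertiary alcohol exists.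

Step 5. The dienolate may polymerize or O-alkylate, and the alkoxide of 10 may attack its own allylic chloride. The fallback sets out from 10 and comes back at 13. The lithium enolate of N-methoxy-N-methylacetamide (LiN(iPr)2, THF, −78 °C) is alkylated with 10 to give 4-[(1S,3S,4S)-4-bromo-3-chloro-1-hydroxy-4-methylcyclohexyl]-N-methoxy-N-methylpent-4-enamide F5, and isopropenylmagnesium bromide (THF, −20 °C) converts it into 13.

**Further compounds**
F1 | step 2 | (1S,2S,4R)-1-bromo-2-chloro-1-methyl-4-(prop-1-en-2-yl)cyclohexane | C=C(C)[C@@H]1CC[C@](C)(Br)[C@@H](Cl)C1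
F2 | step 2 | 1-{[(3S,4S)-4-bromo-3-chloro-4-methylcyclohexyl]oxy}-2,2,6,6-tetramethylpiperidine (both epimers at the oxygen-bearing carbon) | CC1(C)CCCC(C)(C)N1OC1CC[C@](C)(Br)[C@@H](Cl)C1
F3 | step 2 | (3S,4S)-4-bromo-3-chloro-4-methylcyclohexan-1-one | O=C1CC[C@](C)(Br)[C@@H](Cl)C1
F4 | step 3 | (1S,2S,4R)-2-chloro-1-methyl-4-(prop-1-en-2-yl)cyclohexan-1-ol | C=C(C)[C@@H]1CC[C@](C)(O)[C@@H](Cl)C1
F5 | step 5 | 4-[(1S,3S,4S)-4-bromo-3-chloro-1-hydroxy-4-methylcyclohexyl]-N-methoxy-N-methylpent-4-enamide | CON(C)C(=O)CCC(=C)[C@]1(O)CC[C@](C)(Br)[C@@H](Cl)C1
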